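## Structural features

The target is a fully substituted tetrahydrofuran (O1, C2 to C5) in which C2 and C5 each carry a 4-hydroxyphenyl ring and C3 and C4 each carry a 2,4-dihydroxybenzoyl group, so that it is formally a chalcone dimer joined α to α through C3–C4 and bridged by O1 between the two β carbons. The four stereocentres are contiguous: the two aryl groups are cis, the two aroyl groups are cis, and each aroyl group is trans to the aryl group beside it, which makes the compound meso, (2R,3R,4S,5S), with a mirror plane through O1 and the midpoint of C3–C4. C3 and C4 are α to aryl ketones and can be epimerised, whereas C2 and C5 are benzylic ether carbons that cannot be corrected once set. The fragile parts are the six phenols and the two ring C–O bonds, which are benzylic, para to a phenol and β to a ketone and are therefore open to hydrogenolysis, ionisation and β-elimination. The two phenols ortho to the ketones are the awkward ones, because free or as ethers they trap a carbenoid and as esters they can hand their acyl group to a neighbouring enolate. The real difficulty is the 2,5-cis relation, combined with bond formation at C3 next to an oxygenated ortho position. The plan exploits the fact that C2–H is both benzylic and α to O1 while C3 is α to a ketone: C2–C3 can be closed by inserting a C3 keto-carbenoid into the O–CH2–aryl C–H bond of a benzyl ether on the C5 oxygen, five atoms away.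

## Logic of the disconnections

Target numbering (O1, C2–C5) is used for the open-chain compounds as well.

18 to 17: the six phenolic O–acyl bonds are cut. Every phenol must be masked during enolate and carbenoid chemistry, and the two ortho oxygens must be esters because an ether or a free hydroxyl there would capture the carbenoid. One ester type on all six oxygens allows a single unmasking and avoids hydrogenolysis beside two benzylic ring C–O bonds. The forward step must leave C2 and C5 untouched, and any enolisation at C3 or C4 must run towards the arrangement of 18.

17 to 16: the ring bond C2–C3 is cut. This removes the ring and two stereocentres and leaves an open chain that holds only C4 and C5. The forward step needs an electrophilic carbenoid at C3 that selects the ether C–H bond over hydride shift from C4, over the arenes and over the ortho oxygen, and that closes with the two aryl groups cis.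

16 to 13: the C3=N2 unit is replaced by CH2. C3 is the only methylene in 13, so the diazo group can be placed last, after all base-sensitive bond formations. The forward step must enolise C3 and not C4, without β-elimination of the ether and without acyl migration from the ortho esters.

13 to 10 and 12: the benzylic O–CH2 bond is cut. Acid-catalysed alkylation with an imidate spares the β-hydroxy ketone from base. The gain is that the C7 unit at C2 is separated from the chain. The forward step must alkylate a hindered secondary alcohol faster than acid can cyclise or cleave it.

12 to 11 to 8: the imidate C–O bond and then the carbinol C–H bond are cut. Both the C2 and the C5 aryl units thus come from one aldehyde. The forward steps must not disturb the aryl ester.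

10 to 6 and 8: the C4–C5 bond is cut as an aldol retron. This leads back to a symmetric diketone and an aldehyde. The forward step needs mono-enolisation, a Z enolate for the syn adduct, and low temperature throughout.

8 to 7 and 2: the phenolic O–acyl bond is cut; the forward step is a plain acylation.

6 to 3 and 4: the central C3–C4 bond is cut as an enolate alkylation. Both halves are the same aryl methyl ketone at two oxidation levels, so one building block serves twice and the diketone is symmetric by construction. The forward step must join the two carbons under conditions mild enough that the ortho ester does not migrate to carbon and the amine does not cleave the aryl esters.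

4 to 3: the C–Br bond is cut. The forward step must brominate the methyl group once and leave the arene and the esters alone.

3 to 1 and 2: the two phenolic O–acyl bonds are cut; the forward step must also acylate the chelated ortho hydroxyl.

## Other disconnections considered

Alternative 1: The cut is at the two exocyclic bonds C3–C(=O) and C4–C(=O), with the ring and both aryl groups kept. In the forward step the meso cis-2,5-bis[4-(benzyloxy)phenyl]-2,5-dihydrofuran A1 would be treated with PdCl2/CuCl2 under CO in MeOH. Methoxycarbonyl-palladation across C3=C4 and a second CO insertion would give the diester A2.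
- In favour: syn addition from the face away from both aryl groups would set C3 and C4 in exactly the trans, cis, trans pattern in one step. Oxidative bis-alkoxycarbonylation of cyclic alkenes by divalent palladium is an established reaction type.
- Against: the σ-alkylpalladium intermediate at C4 has the ring oxygen β to it, so β-alkoxide elimination with ring opening would compete with CO insertion. The doubly benzylic allylic ether of A1 is exposed to the acid that is formed. A1 itself must first be obtained as the pure cis isomer. A2 still lacks both resorcinol rings, so two esters on adjacent enolisable carbons must be turned into hindered ortho-oxygenated aryl ketones.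
- Comparison: on stereocontrol at C3 and C4 this alternative is the better plan, because the addition is stereospecific and does not rely on a later enolisation. On C2 and C5 the two plans are equal in that both must secure the cis relation (here in the substrate, in the chosen plan during ring closure). Each mechanism has one serious competitor, β-oxygen elimination here and 1,2-hydride shift in the chosen plan. On step economy the chosen plan should be ahead, since both aroyl groups are present from the first step and no late ester-to-ketone conversion is needed.

Alternative 2: The cut lies inside each resorcinol ring, at C1'–C2' and C5'–C6'. In the forward step the bis(propynoyl)tetrahydrofuran A3 would react with two equivalents of 1-methoxy-1,3-bis(trimethylsilyloxy)buta-1,3-diene A4 by Diels–Alder addition, elimination of the silylated leaving group and aromatisation. The product would be A5, the target with benzyl ethers on the two 4-hydroxyphenyl rings.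
- In favour: the regiochemistry of this diene with ynones is dependable and places the hydroxyls ortho and para to the ketone. Four of the six phenols would need no protecting group, and the ortho-hydroxy ketone never meets an enolate or a carbenoid. On protecting-group economy and on mildness of the final bond formations this alternative is the better plan.
- Against: it does not build the ring. A3 already contains the oxolane with all four stereocentres, so another ring synthesis (for instance through A2) must come first. A3 has two adjacent terminal ynones on enolisable carbons β to the ring oxygen and would be sensitive to base and nucleophiles. A benzyl hydrogenolysis beside two benzylic ring C–O bonds still follows.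
- Comparison: structurally this is an end game and not a skeleton-forming move. Mechanistically the cycloaddition–aromatisation is as reliable as the ester methanolysis that ends the chosen plan. On step economy it is clearly worse, because ring construction, ynone installation, annulation and hydrogenolysis add up to more than the eleven steps of the chosen plan.

Alternative 3: The cut is at C3–C4 and O1–C5, assembling the ring at the dihydrofuran level from two three-carbon pieces. In the forward step Mn(OAc)3 (trivalent manganese) would oxidise the 1,3-diketone A6 to its α radical. The radical would add to the α carbon of the chalcone A7, and oxidation of the benzylic radical with capture by the enol oxygen would give the trans-4,5-dihydrofuran A8.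
- In favour: it is the most convergent plan. A6 and A7 both come from the same acetophenone and aldehyde, and the whole carbon skeleton and the ring would form in one step with C4 and C5 trans. No diazo compound or azide is needed. Up to A8 it is the better plan on step economy and on reagent safety.
- Against: A6 is unsymmetrical, so closure through the wrong enol oxygen would give the constitutional isomer with the aryl and aroyl units exchanged at C2 and C3. The C2=C3 bond of A8 is a tetrasubstituted push–pull alkene that must then be reduced with the C2 hydrogen delivered cis to the C5 hydrogen. One face is shielded by the C4 aroyl group and the other by the C5 aryl group, so the 2,5-cis relation is not secured. Reduction forceful enough for this alkene would also threaten the benzyl ethers, the benzylic ring C–O bond and the ketones.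
- Comparison: on C4 and C5 the two plans are equal. On C2, the centre that cannot be corrected, the chosen plan is better, because the insertion sets it under the influence of C5 in a five-membered transition state. On step count this alternative would be shorter only if the reduction and the closure regiochemistry behaved.

Key step: step 10

Remark: all six phenols are carried as pivalate esters, so that the final unmasking is one operation and no arene is electron-rich when the carbenoid is formed. Compounds 10, 13 and 16 are racemic and drawn as one enantiomer; 17 and 18 are meso.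

Assumption: for a 2,5-cis-diaryl ring, the arrangement with each aroyl group trans to the aryl group beside it is taken to be the preferred one at C3 and C4 under enolising conditions.

## Route

Step 1
Reactants: 1 2',4'-dihydroxyacetophenone; 2 pivaloyl chloride
Product: 3 4-acetyl-1,3-phenylene bis(2,2-dimethylpropanoate) [2',4'-bis(pivaloyloxy)acetophenone]
Conditions: 2 (2.5 equiv), Et3N, DMAP (cat.), CH2Cl2, 0 °C to rt
Reagents that add atoms: none
Why: Acylation of both phenols by an acyl chloride under nucleophilic catalysis; the chelated ortho hydroxyl needs the acylpyridinium ion. An ester oxygen ortho to the ketone cannot form an oxonium ylide with the later carbenoid, and the bulky pivalate resists O-to-C migration better than smaller acyl groups.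

Step 2
Reactants: 3 4-acetyl-1,3-phenylene bis(2,2-dimethylpropanoate)
Product: 4 4-(2-bromoacetyl)-1,3-phenylene bis(2,2-dimethylpropanoate)
Conditions: CuBr2 (2.0 equiv), EtOAc/CHCl3, reflux
Reagents that add atoms: copper dibromide (CuBr2), Br[Cu]Br
Why: Heterogeneous α-monobromination of an aryl methyl ketone through its enol, in which two equivalents of the divalent copper salt deliver one bromine and end as insoluble CuBr. The conditions are non-basic and the arene is deactivated by the acyl and acyloxy groups, so neither ester cleavage nor nuclear bromination is expected.

Step 3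
Reactants: 3 4-acetyl-1,3-phenylene bis(2,2-dimethylpropanoate); 4 4-(2-bromoacetyl)-1,3-phenylene bis(2,2-dimethylpropanoate)
Product: 6 1,4-bis[2,4-bis(pivaloyloxy)phenyl]butane-1,4-dione, via chlorozinc enolate 5 (not isolated)
Conditions: ZnCl2 (2.0 equiv), Et3N (1.5 equiv), t-BuOH (1.5 equiv), toluene, rt; 3 (1.5 equiv), 4 (1.0 equiv), rt, 2–3 d; aq. NH4Cl
Reagents that add atoms: zinc dichloride (ZnCl2), Cl[Zn]Cl (zinc and chlorine of 5 only)
Why: Zinc-enolate coupling of a methyl ketone with an α-bromomethyl ketone: ZnCl2 and the tertiary amine generate the zinc enolate 5 of 3 under nearly neutral conditions, and 5 is joined to 4 at carbon (directly, or through an aldolate that collapses by way of a cyclopropanolate), both paths ending in the same symmetric 1,4-diketone. No alkali-metal enolate is present, so O-to-C pivaloyl transfer (Baker–Venkataraman rearrangement) should not compete, and Et3N is used in place of a secondary amine to avoid aminolysis of the aryl esters.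

Step 4
Reactants: 7 4-hydroxybenzaldehyde; 2 pivaloyl chloride
Product: 8 4-formylphenyl pivalate
Conditions: 2 (1.1 equiv), Et3N, CH2Cl2, 0 °C to rt
Reagents that add atoms: none
Why: Phenol acylation with an acyl chloride and an amine base. The ester also lowers the electron density of the arene that will sit on C5 and, through steps 6 to 8, on C2.

Step 5
Reactants: 6 1,4-bis[2,4-bis(pivaloyloxy)phenyl]butane-1,4-dione; 8 4-formylphenyl pivalate
Product: 10 rac-(2S)-2-{(S)-hydroxy[4-(pivaloyloxy)phenyl]methyl}-1,4-bis[2,4-bis(pivaloyloxy)phenyl]butane-1,4-dione (syn aldol), via lithium enolate 9 (not isolated)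
Conditions: 6 (1.5 equiv), LiN(iPr)2 (1.0 equiv), THF, −78 °C; 8 (1.0 equiv), −78 °C, 20 min; AcOH, −78 °C
Reagents that add atoms: none
Why: Directed aldol addition of a lithium ketone enolate to a non-enolisable aldehyde. The aryl ketone should give the Z enolate 9, and a closed chair-like six-membered transition state with the aldehyde aryl group equatorial should give the syn adduct, setting C4 and C5 in the relation that becomes 4,5-trans on the ring. Excess 6 with limiting base favours the mono-enolate, and the cold quench forestalls retro-aldol and acyl migration.

Step 6
Reactants: 8 4-formylphenyl pivalate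
Product: 11 4-(hydroxymethyl)phenyl pivalate
Conditions: NaBH4, THF/EtOH, 0 °C, 20 min; aq. NH4Cl
Reagents that add atoms: none
Why: Chemoselective borohydride reduction of an aryl aldehyde. The hindered aryl pivalate should not be reduced or transesterified in a short time at 0 °C.

Step 7
Reactants: 11 4-(hydroxymethyl)phenyl pivalate
Product: 12 4-(pivaloyloxy)benzyl 2,2,2-trichloroacetimidate
Conditions: Cl3CCN, DBU (cat.), CH2Cl2, 0 °C
Reagents that add atoms: trichloroacetonitrile, N#CC(Cl)(Cl)Cl
Why: Base-catalysed addition of the alcohol to the electron-poor nitrile (trichloroacetimidate formation). No stereocentre is involved.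

Step 8
Reactants: 10 rac-(2S)-2-{(S)-hydroxy[4-(pivaloyloxy)phenyl]methyl}-1,4-bis[2,4-bis(pivaloyloxy)phenyl]butane-1,4-dione; 12 4-(pivaloyloxy)benzyl 2,2,2-trichloroacetimidate
Product: 13 rac-(2S)-2-{(S)-[4-(pivaloyloxy)benzyloxy][4-(pivaloyloxy)phenyl]methyl}-1,4-bis[2,4-bis(pivaloyloxy)phenyl]butane-1,4-dione
Conditions: 12 (1.5 equiv), TfOH (5 mol%), CH2Cl2/cyclohexane, 0 °C to rt
Reagents that add atoms: none
Why: Acid-catalysed O-alkylation with a benzylic trichloroacetimidate: the protonated imidate passes its benzyl group to the hydroxyl and leaves as trichloroacetamide, so the β-hydroxy ketone never meets base (no retro-aldol, no E1cB). The acyloxy group on the carbinol arene slows ionisation at C5, so its configuration should be kept.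

Step 9
Reactants: 13 rac-(2S)-2-{(S)-[4-(pivaloyloxy)benzyloxy][4-(pivaloyloxy)phenyl]methyl}-1,4-bis[2,4-bis(pivaloyloxy)phenyl]butane-1,4-dione
Product: 16 rac-(3S)-2-diazo-3-{(S)-[4-(pivaloyloxy)benzyloxy][4-(pivaloyloxy)phenyl]methyl}-1,4-bis[2,4-bis(pivaloyloxy)phenyl]butane-1,4-dione, via lithium enolate 14 (not isolated), via trifluoroacetyl diketone 15 (not isolated)
Conditions: LiN(SiMe3)2 (1.1 equiv), THF, −78 °C; CF3CO2CH2CF3, −78 °C; cold aq. HCl work-up; then 4-acetamidobenzenesulfonyl azide, Et3N, H2O (1 equiv), MeCN, rt
Reagents that add atoms: 4-acetamidobenzenesulfonyl azide, CC(=O)Nc1ccc(cc1)S(=O)(=O)N=[N+]=[N-]; 2,2,2-trifluoroethyl trifluoroacetate, O=C(OCC(F)(F)F)C(F)(F)F (trifluoroacetyl group of 15 only)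
Why: Detrifluoroacetylative diazo transfer, a Regitz-type transfer to an activated ketone. The amide base should deprotonate the only methylene, C3, because the C4 methine is hindered; Claisen-type trifluoroacetylation gives 15, whose 1,3-dicarbonyl carbon takes two nitrogens from the sulfonyl azide while the trifluoroacetyl group leaves as the N-sulfonyl amide. C4 and C5 are not touched, and the enolate is held at −78 °C to avoid acyl migration and β-elimination of the ether.

Step 10
Reactants: 16 rac-(3S)-2-diazo-3-{(S)-[4-(pivaloyloxy)benzyloxy][4-(pivaloyloxy)phenyl]methyl}-1,4-bis[2,4-bis(pivaloyloxy)phenyl]butane-1,4-dione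
Product: 17 [(2R,3R,4S,5S)-2,5-bis[4-(pivaloyloxy)phenyl]oxolane-3,4-diyl]bis{[2,4-bis(pivaloyloxy)phenyl]methanone} (meso)
Conditions: Rh2(O2CCMe3)4 (2 mol%), CH2Cl2, slow addition of 16 at −78 °C, then warmed only as far as N2 evolution requires (at most 0 °C)
Reagents that add atoms: none
Why: The dirhodium carboxylate (divalent rhodium) adds to the diazo carbon of 16, dinitrogen leaves, and the resulting electrophilic keto-carbenoid at C3 takes up the hydridic benzylic C–H bond of the ether methylene in one three-centre event, forming C2–C3 and releasing the catalyst. The closest known reaction type is the dirhodium-tetracarboxylate-catalysed intramolecular 1,5 C–H insertion of α-diazo ketones into C–H bonds α to an ether oxygen, which gives tetrahydrofurans. The oxolane ring closes in the 1,5 mode through a five-membered, envelope-like transition state made of C3, C4, C5, O1 and C2. C2 is set by the resident C5 centre: of the two diastereotopic benzylic hydrogens, the one whose replacement keeps both aryl groups pseudo-equatorial on the forming ring should react, which places the aryl groups cis across the oxygen. C3 is set by the aroyl group of the carbenoid turning away from the new C2 aryl group (2,3-trans); this centre is enolisable, so a minor epimer can be drained later. The step needs site selectivity for this C–H bond over 1,2-hydride shift from C4, over attack on the C5 aryl ring and over ylide formation at the ortho oxygen. The target bond is activated by both the oxygen and the arene, the C4 hydrogen is α to a ketone and poorly hydridic, and the bulky electron-rich pivalate ligands at low temperature are chosen because such catalysts disfavour β-hydride migration. All arenes carry deactivating acyloxy groups, and the ortho oxygen is an ester and not an ether.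

Step 11
Reactants: 17 [(2R,3R,4S,5S)-2,5-bis[4-(pivaloyloxy)phenyl]oxolane-3,4-diyl]bis{[2,4-bis(pivaloyloxy)phenyl]methanone}
Product: 18 [(2R,3R,4S,5S)-2,5-bis(4-hydroxyphenyl)oxolane-3,4-diyl]bis[(2,4-dihydroxyphenyl)methanone] (meso; the target)
Conditions: NaOMe (8 equiv), MeOH/THF, 0 °C to rt, under Ar; then AcOH
Reagents that add atoms: none
Why: Methoxide transesterification should cleave all six aryl pivalates in one operation, the phenoxides being good leaving groups. Before the ortho phenoxides form, the C3 and C4 methines can enolise reversibly, which gives a minor C3 epimer the chance to settle into the arrangement with each aroyl group trans to the neighbouring aryl group. C2 and C5 should not be affected, since ring opening by β-elimination would be the reverse of a 5-endo closure and is slow at this temperature.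

## Compound list

1 | 2',4'-dihydroxyacetophenone | CC(=O)c1ccc(O)cc1O | starting material
2 | pivaloyl chloride | CC(C)(C)C(Cl)=O | starting material
3 | 4-acetyl-1,3-phenylene bis(2,2-dimethylpropanoate) | CC(=O)c1ccc(OC(=O)C(C)(C)C)cc1OC(=O)C(C)(C)C | intermediate
4 | 4-(2-bromoacetyl)-1,3-phenylene bis(2,2-dimethylpropanoate) | O=C(CBr)c1ccc(OC(=O)C(C)(C)C)cc1OC(=O)C(C)(C)C | intermediate
5 | chlorozinc enolate of 3 | Cl[Zn]OC(=C)c1ccc(OC(=O)C(C)(C)C)cc1OC(=O)C(C)(C)C | intermediate (not isolated)
6 | 1,4-bis[2,4-bis(pivaloyloxy)phenyl]butane-1,4-dione | O=C(CCC(=O)c1ccc(OC(=O)C(C)(C)C)cc1OC(=O)C(C)(C)C)c1ccc(OC(=O)C(C)(C)C)cc1OC(=O)C(C)(C)C | intermediate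
7 | 4-hydroxybenzaldehyde | O=Cc1ccc(O)cc1 | starting material
8 | 4-formylphenyl pivalate | O=Cc1ccc(OC(=O)C(C)(C)C)cc1 | intermediate
9 | lithium (Z)-mono-enolate of 6 | [Li]O/C(=C\CC(=O)c1ccc(OC(=O)C(C)(C)C)cc1OC(=O)C(C)(C)C)c1ccc(OC(=O)C(C)(C)C)cc1OC(=O)C(C)(C)C | intermediate (not isolated)
10 | rac-(2S)-2-{(S)-hydroxy[4-(pivaloyloxy)phenyl]methyl}-1,4-bis[2,4-bis(pivaloyloxy)phenyl]butane-1,4-dione (syn aldol) | O=C(c1ccc(OC(=O)C(C)(C)C)cc1OC(=O)C(C)(C)C)C[C@H](C(=O)c1ccc(OC(=O)C(C)(C)C)cc1OC(=O)C(C)(C)C)[C@@H](c1ccc(OC(=O)C(C)(C)C)cc1)O | intermediate
11 | 4-(hydroxymethyl)phenyl pivalate | OCc1ccc(OC(=O)C(C)(C)C)cc1 | intermediate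
12 | 4-(pivaloyloxy)benzyl 2,2,2-trichloroacetimidate | N=C(OCc1ccc(OC(=O)C(C)(C)C)cc1)C(Cl)(Cl)Cl | intermediate
13 | rac-(2S)-2-{(S)-[4-(pivaloyloxy)benzyloxy][4-(pivaloyloxy)phenyl]methyl}-1,4-bis[2,4-bis(pivaloyloxy)phenyl]butane-1,4-dione | O=C(c1ccc(OC(=O)C(C)(C)C)cc1OC(=O)C(C)(C)C)C[C@H](C(=O)c1ccc(OC(=O)C(C)(C)C)cc1OC(=O)C(C)(C)C)[C@@H](c1ccc(OC(=O)C(C)(C)C)cc1)OCc1ccc(OC(=O)C(C)(C)C)cc1 | intermediate
14 | lithium C3 enolate of 13 | [Li]O/C(=C\[C@H](C(=O)c1ccc(OC(=O)C(C)(C)C)cc1OC(=O)C(C)(C)C)[C@@H](c1ccc(OC(=O)C(C)(C)C)cc1)OCc1ccc(OC(=O)C(C)(C)C)cc1)c1ccc(OC(=O)C(C)(C)C)cc1OC(=O)C(C)(C)C | intermediate (not isolated)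
15 | C3-trifluoroacetyl derivative of 13 (C3 configuration undefined, enolised) | O=C(c1ccc(OC(=O)C(C)(C)C)cc1OC(=O)C(C)(C)C)C(C(=O)C(F)(F)F)[C@H](C(=O)c1ccc(OC(=O)C(C)(C)C)cc1OC(=O)C(C)(C)C)[C@@H](c1ccc(OC(=O)C(C)(C)C)cc1)OCc1ccc(OC(=O)C(C)(C)C)cc1 | intermediate (not isolated)
16 | rac-(3S)-2-diazo-3-{(S)-[4-(pivaloyloxy)benzyloxy][4-(pivaloyloxy)phenyl]methyl}-1,4-bis[2,4-bis(pivaloyloxy)phenyl]butane-1,4-dione | O=C(c1ccc(OC(=O)C(C)(C)C)cc1OC(=O)C(C)(C)C)C(=[N+]=[N-])[C@H](C(=O)c1ccc(OC(=O)C(C)(C)C)cc1OC(=O)C(C)(C)C)[C@@H](c1ccc(OC(=O)C(C)(C)C)cc1)OCc1ccc(OC(=O)C(C)(C)C)cc1 | intermediate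
17 | [(2R,3R,4S,5S)-2,5-bis[4-(pivaloyloxy)phenyl]oxolane-3,4-diyl]bis{[2,4-bis(pivaloyloxy)phenyl]methanone} (meso) | O=C(c1ccc(OC(=O)C(C)(C)C)cc1OC(=O)C(C)(C)C)[C@@H]1[C@H](C(=O)c2ccc(OC(=O)C(C)(C)C)cc2OC(=O)C(C)(C)C)[C@@H](c2ccc(OC(=O)C(C)(C)C)cc2)O[C@H]1c1ccc(OC(=O)C(C)(C)C)cc1 | intermediate
18 | [(2R,3R,4S,5S)-2,5-bis(4-hydroxyphenyl)oxolane-3,4-diyl]bis[(2,4-dihydroxyphenyl)methanone] (meso) | O=C(c1ccc(O)cc1O)[C@@H]1[C@H](C(=O)c2ccc(O)cc2O)[C@@H](c2ccc(O)cc2)O[C@H]1c1ccc(O)cc1 | target

## Step count and least certain steps

Total: 11 steps. Longest linear sequence: 8 steps (1, 2, 3, 5, 8, 9, 10, 11); the branch 4, 6, 7, 8, 9, 10, 11 has 7 steps.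

Step 10 (key step). The most likely failure is 1,2-hydride migration from C4 to the carbenoid carbon. β-Hydride migration is intrinsically fast in alkyl-substituted acceptor carbenoids, and here it would create a doubly conjugated alkene. Lesser risks are attack of the carbenoid on the ortho position of the C5 aryl ring (also a five-membered closure), a slower insertion because the acyloxy group makes the benzylic C–H bond less hydridic than that of an alkoxybenzyl ether, and loss of the 2,5-cis preference if the hydride transfer becomes stepwise. A C3 epimer is not a failure: it should converge in step 11 or on brief treatment of 17 with DBU.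

Fallback: form the same C2–C3 bond and ring by a polar closure that needs no carbenoid. Compound 10 would be treated with Me3SiOTf/Et3N to give its bis(trimethylsilyl) derivative F1 (silyl ether at the C5 oxygen and silyl enol ether at C3). F1 and aldehyde 8 with catalytic Me3SiOTf in CH2Cl2 at −78 °C should form an oxocarbenium ion on the C5 oxygen, which the C3 enol silane attacks to give 17. This ring closure is the one that operates in Lewis-acid-catalysed additions of aldehydes to donor–acceptor cyclopropanes, where an envelope with both aryl groups pseudo-equatorial favours cis-2,5-diaryl tetrahydrofurans. The fallback sets out from 10 (with 8) and returns at 17, bypassing 11 to 16.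

Step 9. The likely failures are competitive deprotonation at C4 followed by β-elimination of the benzyloxy group, and pivaloyl migration from the ortho ester to the C3 enolate if the enolate warms.

Fallback: avoid the metal amide. Compound 13 would be condensed with tert-butoxybis(dimethylamino)methane (THF, 50 °C) to the enaminone F2. Only a methylene can form the aminomethylene unit, so regiochemistry at C3 is inherent. Diazo transfer to F2 with 4-acetamidobenzenesulfonyl azide in MeCN should then give 16, with loss of the N-sulfonyl formamidine. The fallback sets out from 13 and returns at 16.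

Step 8. The likely failure is acid-induced cyclisation of the γ-hydroxy ketone onto the C1 ketone with dehydration, or retro-aldol cleavage, either of which could outpace the slow alkylation of a hindered secondary alcohol.

Fallback: form C4–C5 and the ether together so that no free alcohol exists. Compound 6 (in excess) with Me3SiOTf/Et3N would give the mono(trimethylsilyl) enol ether F3, and 11 with Me3SiCl/Et3N would give the trimethylsilyl ether F4. Aldehyde 8, F4 and F3 with catalytic Me3SiOTf in CH2Cl2 at −78 °C should give 13 directly, by a Mukaiyama-type addition of the enol silane to the oxocarbenium ion formed from aldehyde and silyl ether. Either C4 epimer is usable because C4 can be corrected later by enolisation. The fallback sets out from 6 (with 8 and 11) and returns at 13, bypassing 10 and 12.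

Step 3. The likely failures are slow or incomplete coupling of two ortho-substituted, hindered partners, displacement of bromide by the amine, and epoxide formation by attack of the enolate oxygen-side aldolate on the bromomethyl carbon.

Fallback: build the central bond by oxidative dimerisation of a neutral enol derivative, so that no bromide and no amine-sensitive electrophile is involved. Compound 3 would be treated with Me3SiOTf/Et3N in CH2Cl2 at 0 °C to give the trimethylsilyl enol ether F5. F5 with Ag2O in DMSO at 65 °C should couple at carbon to give 6, a known route from silyl enol ethers of aryl methyl ketones to 1,4-diaryl-1,4-diketones, with silver metal precipitating. The fallback sets out from 3 and returns at 6, bypassing 4 and 5.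

## Further compounds

F1 | step 10 | bis(trimethylsilyl) derivative of 10 (C5 silyl ether, C3 Z silyl enol ether) | C[Si](C)(C)O/C(=C\[C@H](C(=O)c1ccc(OC(=O)C(C)(C)C)cc1OC(=O)C(C)(C)C)[C@@H](c1ccc(OC(=O)C(C)(C)C)cc1)O[Si](C)(C)C)c1ccc(OC(=O)C(C)(C)C)cc1OC(=O)C(C)(C)C
F2 | step 9 | C3 (dimethylamino)methylene derivative of 13 (enaminone, alkene geometry undefined) | CN(C)C=C(C(=O)c1ccc(OC(=O)C(C)(C)C)cc1OC(=O)C(C)(C)C)[C@H](C(=O)c1ccc(OC(=O)C(C)(C)C)cc1OC(=O)C(C)(C)C)[C@@H](c1ccc(OC(=O)C(C)(C)C)cc1)OCc1ccc(OC(=O)C(C)(C)C)cc1
F3 | step 8 | mono(trimethylsilyl) enol ether of 6 | C[Si](C)(C)O/C(=C\CC(=O)c1ccc(OC(=O)C(C)(C)C)cc1OC(=O)C(C)(C)C)c1ccc(OC(=O)C(C)(C)C)cc1OC(=O)C(C)(C)C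
F4 | step 8 | 4-[(trimethylsilyloxy)methyl]phenyl pivalate | C[Si](C)(C)OCc1ccc(OC(=O)C(C)(C)C)cc1
F5 | step 3 | trimethylsilyl enol ether of 3 | C[Si](C)(C)OC(=C)c1ccc(OC(=O)C(C)(C)C)cc1OC(=O)C(C)(C)C
A1 | alternative 1 | cis-2,5-bis[4-(benzyloxy)phenyl]-2,5-dihydrofuran (meso) | C1=C[C@@H](c2ccc(OCc3ccccc3)cc2)O[C@H]1c1ccc(OCc2ccccc2)cc1
A2 | alternative 1 | dimethyl (2R,3R,4S,5S)-2,5-bis[4-(benzyloxy)phenyl]oxolane-3,4-dicarboxylate (meso) | COC(=O)[C@@H]1[C@H](C(=O)OC)[C@@H](c2ccc(OCc3ccccc3)cc2)O[C@H]1c1ccc(OCc2ccccc2)cc1
A3 | alternative 2 | (2R,3R,4S,5S)-2,5-bis[4-(benzyloxy)phenyl]-3,4-di(prop-2-ynoyl)oxolane (meso) | C#CC(=O)[C@@H]1[C@H](C(=O)C#C)[C@@H](c2ccc(OCc3ccccc3)cc2)O[C@H]1c1ccc(OCc2ccccc2)cc1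
A4 | alternative 2 | 1-methoxy-1,3-bis(trimethylsilyloxy)buta-1,3-diene | COC(=CC(=C)O[Si](C)(C)C)O[Si](C)(C)C
A5 | alternative 2 | target with benzyl ethers on the two 4-hydroxyphenyl groups (meso) | O=C(c1ccc(O)cc1O)[C@@H]1[C@H](C(=O)c2ccc(O)cc2O)[C@@H](c2ccc(OCc3ccccc3)cc2)O[C@H]1c1ccc(OCc2ccccc2)cc1
A6 | alternative 3 | 1-[2,4-bis(benzyloxy)phenyl]-3-[4-(benzyloxy)phenyl]propane-1,3-dione | O=C(CC(=O)c1ccc(OCc2ccccc2)cc1)c1ccc(OCc2ccccc2)cc1OCc1ccccc1
A7 | alternative 3 | (E)-1-[2,4-bis(benzyloxy)phenyl]-3-[4-(benzyloxy)phenyl]prop-2-en-1-one | O=C(/C=C/c1ccc(OCc2ccccc2)cc1)c1ccc(OCc2ccccc2)cc1OCc1ccccc1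
A8 | alternative 3 | trans-3,4-bis[2,4-bis(benzyloxy)benzoyl]-2,5-bis[4-(benzyloxy)phenyl]-4,5-dihydrofuran (racemic) | O=C(c1ccc(OCc2ccccc2)cc1OCc1ccccc1)C1=C(c2ccc(OCc3ccccc3)cc2)O[C@@H](c2ccc(OCc3ccccc3)cc2)[C@@H]1C(=O)c1ccc(OCc2ccccc2)cc1OCc1ccccc1
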